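**Plan**

- Numbering of each outer ring: C1 butanoyl carbon, C2 its neighbour toward the methyl group, C3 methyl carbon, C4, C5 bridge-bearing carbon, C6. The two outer rings differ: ring A has 2-OH, 4-OMe, 6-OH; ring C has 2-OMe, 4-OH, 6-OH.
- Retrosynthesis: the five O-protecting groups go last; then both outer rings are cut at C1–C2 and C5–C6, giving one alkoxy ynone (C6 and C1) and a ring B-bound bis(vinylketene acetal); then the two CH2–C5 bonds are cut.
- Enabling feature: ring A C2(OH)–C3(Me)–C4(OMe)–C5 and ring C C2(OMe)–C3(Me)–C4(OH)–C5 are 1,1,3-trioxygenated diene units, and in both rings C6–O with the C1 butanoyl group is an acyl ynol ether. Ring A therefore needs a methyl silyl ketene acetal with 3-OMe, ring C a dimethyl ketene acetal with 3-OSiMe3.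
- Forward: ring B (from 2,4,6-trihydroxyacetophenone) is diformylated, benzylated, reduced and acetylated; two different parent dienes are attached by SN1 alkylation; one enolisation–silylation gives the unsymmetrical bis-diene; a double annulation with 1-isopropoxyhex-1-yn-3-one closes rings A and C together; BCl3 removes three benzyl and two isopropyl groups.
- An isopropyl (not a primary alkyl) ynol ether is used because a secondary alkyl aryl ether is cleaved by BCl3 without touching methyl ethers.
- Stereochemistry: the target has no stereocentre; only the (Z) geometry of the two diene termini matters, and it is set in the enolisation.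

Key step: step 15

Remark: alkene geometries drawn for 2, 3, 14 and 15 are the expected major ones; they have no consequence because these carbons become aromatic.

**Step 1**
Reactants: 1 methyl 2-methyl-3-oxobutanoate
Product: 2 methyl (2E)-3-methoxy-2-methylbut-2-enoate
Conditions: HC(OMe)3, H2SO4 (cat.), MeOH, rt; then distillation
Reagents that add atoms: trimethyl orthoformate, COC(OC)OC
Why: Acid-catalysed enol ether formation from a β-keto ester with an orthoformate should give the conjugated β-methoxy enoate, the known precursor of 2-methyl Brassard-type dienes.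

**Step 2**
Reactants: 2 methyl (2E)-3-methoxy-2-methylbut-2-enoate
Product: 3 (1E)-1,3-dimethoxy-2-methyl-1-(trimethylsilyloxy)buta-1,3-diene
Conditions: Me3SiCl, LiN(iPr)2, THF, −78 °C → rt; pentane, filtration, distillation
Reagents that add atoms: chlorotrimethylsilane, C[Si](C)(C)Cl
Why: Kinetic γ-deprotonation of the β-methoxy enoate with in situ O-silylation is the standard silyl ketene acetal route to Brassard-type dienes.

**Step 3**
Reactants: 4 trimethyl orthopropionate
Product: 5 1,1-dimethoxyprop-1-ene
Conditions: Me3SiOTf, iPr2NEt, pentane, −20 °C → rt; distillation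
Reagents that add atoms: none
Why: Silyl triflate ionises the ortho ester to the dialkoxycarbenium ion and the hindered amine deprotonates it, the usual alcohol elimination from acetals and ortho esters to enol ethers and ketene acetals.

**Step 4**
Reactants: 5 1,1-dimethoxyprop-1-ene, 6 acetyl chloride
Product: 7 4,4-dimethoxy-3-methylbut-3-en-2-one
Conditions: Et3N, Et2O, 0 °C → rt
Reagents that add atoms: none
Why: C-acylation of a ketene acetal by an acid chloride, followed by deprotonation of the dialkoxycarbenium ion by the amine, is the classical route to acylketene acetals.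

**Step 5**
Reactants: 7 4,4-dimethoxy-3-methylbut-3-en-2-one
Product: 8 1,1-dimethoxy-2-methyl-3-(trimethylsilyloxy)buta-1,3-diene
Conditions: Me3SiCl, LiN(iPr)2, THF, −78 °C → rt; pentane, filtration, distillation
Reagents that add atoms: chlorotrimethylsilane, C[Si](C)(C)Cl
Why: Kinetic deprotonation of the only enolisable position (the acetyl methyl group) with O-silylation gives the 1,1-dimethoxy-3-silyloxy diene (silyl enol ether formation).

**Step 6**
Reactants: 9 2,4,6-trihydroxyacetophenone
Product: 10 5-acetyl-2,4,6-trihydroxybenzene-1,3-dicarbaldehyde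
Conditions: Cl2CHOMe, TiCl4, CH2Cl2, 0 °C → rt; then 1 M HCl, 0 °C
Reagents that add atoms: dichloromethyl methyl ether, COC(Cl)Cl; water, O
Why: Rieche formylation: the titanium phenoxide directs the electrophile to the two free ring carbons, each flanked by two hydroxyls, and aqueous acid hydrolyses the α-chloro ethers to the aldehydes, as known for acylphloroglucinols.

**Step 7**
Reactants: 10 5-acetyl-2,4,6-trihydroxybenzene-1,3-dicarbaldehyde
Product: 11 5-acetyl-2,4,6-tris(benzyloxy)benzene-1,3-dicarbaldehyde
Conditions: BnBr, K2CO3, Bu4NI (cat.), DMF, 60 °C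
Reagents that add atoms: benzyl bromide, BrCc1ccccc1
Why: Williamson ether synthesis in a dipolar aprotic solvent; every ring carbon is substituted, so benzylation of the three acidic, carbonyl-chelated phenoxides should end on oxygen.

**Step 8**
Reactants: 11 5-acetyl-2,4,6-tris(benzyloxy)benzene-1,3-dicarbaldehyde
Product: 12 1-[2,4,6-tris(benzyloxy)-3,5-bis(hydroxymethyl)phenyl]ethan-1-one
Conditions: NaBH4, THF/MeOH, −20 → 0 °C
Reagents that add atoms: none
Why: Chemoselective borohydride reduction: the two aldehydes react much faster than the methyl ketone, which is shielded by two ortho benzyloxy groups and twisted out of the ring plane.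

**Step 9**
Reactants: 12 1-[2,4,6-tris(benzyloxy)-3,5-bis(hydroxymethyl)phenyl]ethan-1-one
Product: 13 [5-acetyl-2,4,6-tris(benzyloxy)-1,3-phenylene]bis(methylene) diacetate
Conditions: Ac2O, pyridine, DMAP (cat.), CH2Cl2, rt
Reagents that add atoms: acetic anhydride, CC(=O)OC(C)=O
Why: DMAP-catalysed acyl transfer acetylates both primary benzylic alcohols and gives storable precursors of the stabilised 2,4,6-trialkoxybenzylic cations.

**Step 10**
Reactants: 13 [5-acetyl-2,4,6-tris(benzyloxy)-1,3-phenylene]bis(methylene) diacetate, 3 (1E)-1,3-dimethoxy-2-methyl-1-(trimethylsilyloxy)buta-1,3-diene, 8 1,1-dimethoxy-2-methyl-3-(trimethylsilyloxy)buta-1,3-diene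
Product: 14 methyl (2E)-5-[3-acetyl-2,4,6-tris(benzyloxy)-5-(5,5-dimethoxy-4-methyl-3-oxopent-4-en-1-yl)phenyl]-3-methoxy-2-methylpent-2-enoate
Conditions: 3 (1 equiv), 8 (1 equiv), Me3SiOTf (5 mol %), CH2Cl2, −78 → −40 °C; then Et3N; chromatography on Et3N-treated silica
Reagents that add atoms: none
Why: Vinylogous Mukaiyama-type SN1 alkylation: catalytic silyl triflate ionises each benzylic acetate and either silyl diene captures the cation at its unsubstituted terminal carbon while the ring B ketone stays inert; because the two benzylic positions are equivalent the step is statistical, so at most half of the material can become 14, which should differ enough in polarity from the two symmetrical bis-adducts to be separated.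

**Step 11**
Reactants: 14 methyl (2E)-5-[3-acetyl-2,4,6-tris(benzyloxy)-5-(5,5-dimethoxy-4-methyl-3-oxopent-4-en-1-yl)phenyl]-3-methoxy-2-methylpent-2-enoate
Product: 15 ring B tris(benzyl ether) bearing a 1-(trimethylsilyloxy)vinyl group, a (2Z,4E)-3,5-dimethoxy-4-methyl-5-(trimethylsilyloxy)penta-2,4-dien-1-yl arm and a (2Z)-5,5-dimethoxy-4-methyl-3-(trimethylsilyloxy)penta-2,4-dien-1-yl arm
Conditions: Me3SiCl (5 equiv), LiN(iPr)2 (3.5 equiv), THF, −78 → −40 °C; pentane, filtration under argon; used crude
Reagents that add atoms: chlorotrimethylsilane, C[Si](C)(C)Cl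
Why: Kinetic enolisation with in situ silylation turns the ring B methyl ketone into its silyl enol ether (a transient protecting group), the β-methoxy enoate into the methyl silyl ketene acetal (γ-deprotonation) and the acylketene acetal into the (Z)-silyl enol ether (α'-deprotonation), in both arms with the ring B CH2 on the outer position of the diene terminus where allylic strain is smallest.

**Step 12**
Reactants: 16 butanoyl chloride
Product: 17 N-methoxy-N-methylbutanamide
Conditions: MeNH(OMe)·HCl, Et3N, CH2Cl2, 0 °C → rt
Reagents that add atoms: N,O-dimethylhydroxylamine hydrochloride, CNOC.Cl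
Why: Acylation of the hydroxylamine by the acid chloride gives the Weinreb amide.

**Step 13**
Reactants: 18 propan-2-ol, 19 trichloroethylene
Product: 20 (E)-1,2-dichloro-1-(propan-2-yloxy)ethene
Conditions: KH, THF, 0 °C; then 19, −50 °C → rt; distillation
Reagents that add atoms: none
Why: Base-induced elimination–addition of the potassium alkoxide to trichloroethylene is the established first stage of the dichlorovinyl ether route to ynol ethers.

**Step 14**
Reactants: 20 (E)-1,2-dichloro-1-(propan-2-yloxy)ethene, 17 N-methoxy-N-methylbutanamide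
Product: 22 1-(propan-2-yloxy)hex-1-yn-3-one, via lithium (propan-2-yloxy)ethynide 21 (not isolated)
Conditions: n-BuLi (2.2 equiv), THF, −78 → −40 °C; then 17, −78 → 0 °C; pH 7 buffer; stored cold
Reagents that add atoms: none
Why: Elimination and chlorine–lithium exchange give the lithium alkoxyacetylide 21, whose addition to the Weinreb amide stops at the chelated tetrahedral adduct and releases the ynone only on buffered work-up (Weinreb ketone synthesis).

**Step 15**
Reactants: 15 ring B-bound unsymmetrical bis(vinylketene acetal), 22 1-(propan-2-yloxy)hex-1-yn-3-one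
Product: 24 protected trimer (ring B tris(benzyl ether) carrying isopropyl ethers at C6 of rings A and C), via bis-cyclohexadiene cycloadduct 23 (not isolated)
Conditions: 22 (2.5 equiv), Me3SiOTf (20 mol %), CH2Cl2, −78 → −30 °C; then 1 M HCl, THF, 0 °C → rt
Reagents that add atoms: none
Why: Proposed new method: Me3SiOTf silylates the carbonyl oxygen of the alkynylogous ester 22; the terminal diene carbon of each arm (future C5) attacks the alkoxy-bearing alkyne carbon (future C6), and the 1-silyloxy-3-alkoxyallene so formed closes with its central carbon (future C1) onto the dioxygenated carbenium carbon (future C2), releasing the silyl cation, the concerted asynchronous (4+2) cycloaddition being the limiting alternative that leads to the same adduct 23. The closest known reaction type is the cycloaddition–aromatisation of Brassard-type vinylketene acetals and of 1,1-dimethoxy-3-silyloxy dienes with acetylenic ketones and esters to resorcinol ethers, together with Lewis-acid-mediated Mukaiyama–Michael additions of silyl ketene acetals to ynones; an ynone bearing an alkoxy group on the alkyne has not been used in this role. Rings A and C each close as a six-membered carbocycle by (4+2) annulation, in the stepwise reading a 6-(enolexo)-exo-trig closure, and dilute acid then expels methanol across C2 and C5 of each ring, which leaves OSiMe3 (then OH) at C2 of ring A but OMe at C2 of ring C, frees the C4 hydroxyl of ring C and returns the ring B silyl enol ether to the acetyl group. No stereocentre survives, since C2 and C5 of 23 become aromatic carbons. The step needs regiocontrol (butanoyl next to the former ketene acetal carbon), which follows from pairing the most nucleophilic diene terminus with the unhindered, oxygen-stabilised sp carbon of the activated ynone (the other closure would be four-membered), and it needs s-cis dienes, which the outward (Z) placement of the ring B arm on both termini allows. Chemoselectivity over the ring B silyl enol ether rests on the far higher nucleophilicity of the two vinylketene acetals, and the low temperature spares the isopropyl ynol ether and the benzyl ethers.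

**Step 16**
Reactants: 24 protected trimer
Product: 25 target trimer (CNP0184345.0)
Conditions: BCl3, C6HMe5, CH2Cl2, −78 → 0 °C; then MeOH
Reagents that add atoms: none
Why: Lewis-acid ether cleavage: BCl3 removes aryl benzyl ethers (benzyl cation trapped by pentamethylbenzene) and secondary alkyl aryl ethers by an SN1-type path at low temperature, the isopropyl ether of ring C with chelation help from the ketone, while the 4-OMe of ring A has no chelating neighbour and the 2-OMe of ring C is the second ortho ether of a ketone already held as a boron chelate, where BCl3 dealkylation is known to stop.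

**Compound list**

1 | methyl 2-methyl-3-oxobutanoate | COC(=O)C(C)C(C)=O | starting material
2 | methyl (2E)-3-methoxy-2-methylbut-2-enoate | CO/C(C)=C(\C)C(=O)OC | intermediate
3 | (1E)-1,3-dimethoxy-2-methyl-1-(trimethylsilyloxy)buta-1,3-diene | C=C(OC)/C(C)=C(\OC)O[Si](C)(C)C | intermediate
4 | trimethyl orthopropionate (1,1,1-trimethoxypropane) | CCC(OC)(OC)OC | starting material
5 | 1,1-dimethoxyprop-1-ene | CC=C(OC)OC | intermediate
6 | acetyl chloride | CC(Cl)=O | starting material
7 | 4,4-dimethoxy-3-methylbut-3-en-2-one | CC(=O)C(C)=C(OC)OC | intermediate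
8 | 1,1-dimethoxy-2-methyl-3-(trimethylsilyloxy)buta-1,3-diene | C=C(O[Si](C)(C)C)C(C)=C(OC)OC | intermediate
9 | 2,4,6-trihydroxyacetophenone | CC(=O)c1c(O)cc(O)cc1O | starting material
10 | 5-acetyl-2,4,6-trihydroxybenzene-1,3-dicarbaldehyde | CC(=O)c1c(O)c(C=O)c(O)c(C=O)c1O | intermediate
11 | 5-acetyl-2,4,6-tris(benzyloxy)benzene-1,3-dicarbaldehyde | CC(=O)c1c(OCc2ccccc2)c(C=O)c(OCc2ccccc2)c(C=O)c1OCc1ccccc1 | intermediate
12 | 1-[2,4,6-tris(benzyloxy)-3,5-bis(hydroxymethyl)phenyl]ethan-1-one | CC(=O)c1c(OCc2ccccc2)c(CO)c(OCc2ccccc2)c(CO)c1OCc1ccccc1 | intermediate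
13 | [5-acetyl-2,4,6-tris(benzyloxy)-1,3-phenylene]bis(methylene) diacetate | CC(=O)c1c(OCc2ccccc2)c(COC(C)=O)c(OCc2ccccc2)c(COC(C)=O)c1OCc1ccccc1 | intermediate
14 | methyl (2E)-5-[3-acetyl-2,4,6-tris(benzyloxy)-5-(5,5-dimethoxy-4-methyl-3-oxopent-4-en-1-yl)phenyl]-3-methoxy-2-methylpent-2-enoate | CC(=O)c1c(OCc2ccccc2)c(CC/C(OC)=C(/C)C(=O)OC)c(OCc2ccccc2)c(CCC(=O)C(C)=C(OC)OC)c1OCc1ccccc1 | intermediate
15 | ring B tris(benzyl ether) with 1-(trimethylsilyloxy)vinyl group, (2Z,4E)-3,5-dimethoxy-4-methyl-5-(trimethylsilyloxy)penta-2,4-dien-1-yl arm and (2Z)-5,5-dimethoxy-4-methyl-3-(trimethylsilyloxy)penta-2,4-dien-1-yl arm | C=C(O[Si](C)(C)C)c1c(OCc2ccccc2)c(C/C=C(\OC)/C(C)=C(\OC)O[Si](C)(C)C)c(OCc2ccccc2)c(C/C=C(\O[Si](C)(C)C)C(C)=C(OC)OC)c1OCc1ccccc1 | intermediate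
16 | butanoyl chloride | CCCC(Cl)=O | starting material
17 | N-methoxy-N-methylbutanamide | CCCC(=O)N(C)OC | intermediate
18 | propan-2-ol | CC(C)O | starting material
19 | trichloroethylene | ClC=C(Cl)Cl | starting material
20 | (E)-1,2-dichloro-1-(propan-2-yloxy)ethene | CC(C)O/C(Cl)=C\Cl | intermediate
21 | lithium (propan-2-yloxy)ethynide | [Li]C#COC(C)C | intermediate
22 | 1-(propan-2-yloxy)hex-1-yn-3-one | CCCC(=O)C#COC(C)C | intermediate
23 | bis-cyclohexadiene cycloadduct (two cyclohexa-1,4-diene rings on ring B, mixture of stereoisomers at the sp3 ring carbons) | C=C(O[Si](C)(C)C)c1c(OCc2ccccc2)c(CC2C(OC)=C(C)C(OC)(O[Si](C)(C)C)C(C(=O)CCC)=C2OC(C)C)c(OCc2ccccc2)c(CC2C(O[Si](C)(C)C)=C(C)C(OC)(OC)C(C(=O)CCC)=C2OC(C)C)c1OCc1ccccc1 | intermediate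
24 | protected trimer: ring B tris(benzyl ether); ring A 2-OH, 4-OMe, 6-O-isopropyl; ring C 2-OMe, 4-OH, 6-O-isopropyl | CC(=O)c1c(OCc2ccccc2)c(Cc2c(OC(C)C)c(C(=O)CCC)c(O)c(C)c2OC)c(OCc2ccccc2)c(Cc2c(OC(C)C)c(C(=O)CCC)c(OC)c(C)c2O)c1OCc1ccccc1 | intermediate
25 | target trimer CNP0184345.0 | CCCC(=O)c1c(O)c(C)c(OC)c(Cc2c(O)c(Cc3c(O)c(C)c(OC)c(C(=O)CCC)c3O)c(O)c(C(C)=O)c2O)c1O | target

**Totals and risks**

Total step count: 16. Longest linear sequence: 8 steps (9 → 10 → 11 → 12 → 13 → 14 → 15 → 24 → 25).

Steps most likely to fail:

1. Step 15 (the proposed new method). The conjugate addition may stop at the open-chain adduct without ring closure, the diene may add to the carbonyl carbon instead, or the ynol ether may fragment under the silyl Lewis acid. Fallback, setting out from 9 and 16 and returning at 25, uses the established methylene-bridge chemistry of acylphloroglucinols. Double aminomethylation of 9 (aqueous Me2NH, CH2O, EtOH) would give the bis-Mannich base 1-{3,5-bis[(dimethylamino)methyl]-2,4,6-trihydroxyphenyl}ethan-1-one F1. Commercial 2-methylphloroglucinol would be partially O-methylated (MeOH, HCl) and the ortho monomethyl ether 5-methoxy-4-methylbenzene-1,3-diol F2 separated. Friedel–Crafts acylation of F2 with 16 (AlCl3, nitrobenzene) can occur at either free ring carbon and should give aspidinol F3 (acyl between the two hydroxyls) and its isomer 1-(4,6-dihydroxy-2-methoxy-3-methylphenyl)butan-1-one F4 (acyl between hydroxyl and methoxyl), which are separated. Heating F1 with one equivalent each of F3 and F4 (dioxane, 80 °C) releases dimethylamine; the ortho-quinone methides are trapped at the single free ring carbon of each monomer, and the mixed trimer 25 is separated from the two symmetrical trimers.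

2. Step 16. Over-cleavage may occur: loss of the methyl ether next to the ring C ketone or of the hindered ring A methyl ether, or acid-induced scission of the diarylmethane bridges before the non-chelated isopropyl ether of ring A has gone. Fallback, setting out from 15, 17 and 19 and returning at 25, carries the C6 oxygens as benzyl ethers so that hydrogenolysis replaces all Lewis-acid dealkylation. Benzyl alcohol and 19 (KH, THF) would give benzyl (E)-1,2-dichlorovinyl ether F5; n-BuLi converts it into lithium (benzyloxy)ethynide F6, which is acylated by 17 to 1-(benzyloxy)hex-1-yn-3-one F7 (kept cold, since benzyl ynol ethers rearrange on warming). Annulation of 15 with F7 under the conditions of step 15 would pass through the bis-cycloadduct F8 and give the pentabenzyl ether F9; hydrogenolysis (H2, Pd/C, EtOAc) then gives 25.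

3. Step 10. The silyl Lewis acid may O-demethylate the acylketene acetal arm, or the benzylic cations may be consumed unproductively before the dienes capture them. Fallback, setting out from 12 (with 2 and 7) and returning at 14, attaches the arms under basic conditions. PBr3 (CH2Cl2, 0 °C) would convert 12 into 1-[2,4,6-tris(benzyloxy)-3,5-bis(bromomethyl)phenyl]ethan-1-one F10. F10 is added at −78 °C to an excess of a 1:1 mixture of the lithium dienolate of 2 F11 and the lithium enolate of 7 F12 (each from LiN(iPr)2, THF). γ-Alkylation of F11 and α'-alkylation of F12 should give 14, again statistically, the excess of enolate compensating for any proton transfer from the ring B ketone.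

**Further compounds**

F1 | step 15 | 1-{3,5-bis[(dimethylamino)methyl]-2,4,6-trihydroxyphenyl}ethan-1-one | CC(=O)c1c(O)c(CN(C)C)c(O)c(CN(C)C)c1O
F2 | step 15 | 5-methoxy-4-methylbenzene-1,3-diol | Cc1c(O)cc(O)cc1OC
F3 | step 15 | aspidinol, 1-(2,6-dihydroxy-4-methoxy-3-methylphenyl)butan-1-one | CCCC(=O)c1c(O)cc(OC)c(C)c1O
F4 | step 15 | 1-(4,6-dihydroxy-2-methoxy-3-methylphenyl)butan-1-one | CCCC(=O)c1c(O)cc(O)c(C)c1OC
F5 | step 16 | benzyl (E)-1,2-dichlorovinyl ether | c1ccccc1CO/C(Cl)=C\Cl
F6 | step 16 | lithium (benzyloxy)ethynide | [Li]C#COCc1ccccc1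
F7 | step 16 | 1-(benzyloxy)hex-1-yn-3-one | CCCC(=O)C#COCc1ccccc1
F8 | step 16 | bis-cyclohexadiene cycloadduct with benzyl enol ethers at C6 of both new rings (mixture of stereoisomers) | C=C(O[Si](C)(C)C)c1c(OCc2ccccc2)c(CC2C(OC)=C(C)C(OC)(O[Si](C)(C)C)C(C(=O)CCC)=C2OCc2ccccc2)c(OCc2ccccc2)c(CC2C(O[Si](C)(C)C)=C(C)C(OC)(OC)C(C(=O)CCC)=C2OCc2ccccc2)c1OCc1ccccc1
F9 | step 16 | pentabenzyl ether of the trimer (ring B tris(benzyl ether), benzyl ethers at C6 of rings A and C) | CC(=O)c1c(OCc2ccccc2)c(Cc2c(OCc3ccccc3)c(C(=O)CCC)c(O)c(C)c2OC)c(OCc2ccccc2)c(Cc2c(OCc3ccccc3)c(C(=O)CCC)c(OC)c(C)c2O)c1OCc1ccccc1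
F10 | step 10 | 1-[2,4,6-tris(benzyloxy)-3,5-bis(bromomethyl)phenyl]ethan-1-one | CC(=O)c1c(OCc2ccccc2)c(CBr)c(OCc2ccccc2)c(CBr)c1OCc1ccccc1
F11 | step 10 | lithium dienolate of methyl 3-methoxy-2-methylbut-2-enoate | [Li]OC(OC)=C(C)C(=C)OC
F12 | step 10 | lithium enolate of 4,4-dimethoxy-3-methylbut-3-en-2-one | [Li]OC(=C)C(C)=C(OC)OC
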